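**Retrosynthetic overview**

1. The dihydropyran ring of the flavan is closed last, by intramolecular Mitsunobu etherification with inversion of an (R)-1,3-diarylpropan-1-ol; its three-carbon bridge comes from a Claisen–Schmidt condensation of a ring B methyl ketone with a ring A aldehyde, conjugate reduction and asymmetric transfer hydrogenation.
2. The prenyl group is moved from the C8 oxygen to C7 of ring B by aromatic Claisen rearrangement of a 1,1-dimethylallyl ether.
3. The 2,2-dimethyl-2H-pyran ring is not closed at its final size: an aryne (triple bond between the future C4a and C8a) and an enal first give a four-membered 2H-benzoxete (O1, C4, C4a, C8a), which opens to an ortho-quinone methide and recloses by oxa-6π electrocyclisation, a ring expansion by the alkene carbons C3 and C2.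
4. Enabling feature: O1 and C4 sit on adjacent arene carbons and the ring holds the C3=C4 alkene next to quaternary C2, so the pyran is the valence isomer of an ortho-quinone methide; the hydroxyl on C8, next to C8a, is carried as a boronate that steers the aldehyde oxygen to C8a and is later oxidised to that hydroxyl.
5. Ring order: ring B (bought) → benzoxete → pyran ring of the chromene → dihydropyran ring of the flavan; ring A is bought.

Key step: step 5

Remark: locants C2 to C8a are those of the 2H-chromene unit of ring B; the reagents named under the steps are taken as purchasable.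

**Route**

Step 1
Reactants: 1 1-(3,5-dibromo-4-hydroxyphenyl)ethan-1-one
Product: 2 2,6-dibromo-4-(2-methyl-1,3-dioxolan-2-yl)phenol
Conditions: HOCH2CH2OH, TsOH·H2O (cat.), toluene, reflux, azeotropic removal of water
Reagents that add atoms: ethane-1,2-diol, OCCO
Why: Acid-catalysed ketalisation masks the enolisable acetyl group as a dioxolane so that it should survive the organolithium steps and stay inert toward the aryne.

Step 2
Reactants: 2 2,6-dibromo-4-(2-methyl-1,3-dioxolan-2-yl)phenol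
Product: 4 2-bromo-4-(2-methyl-1,3-dioxolan-2-yl)-6-(trimethylsilyl)phenol, via aryl trimethylsilyl ether 3 (not isolated)
Conditions: (Me3Si)2NH, THF, 65 °C; concentrate; n-BuLi (1.05 equiv), THF, −78 → 20 °C; aq. NH4Cl
Reagents that add atoms: hexamethyldisilazane, C[Si](C)(C)N[Si](C)(C)C
Why: O-silylation followed by bromine–lithium exchange should trigger a retro-Brook rearrangement (1,3-shift of silicon from oxygen to carbon), and one equivalent of n-BuLi limits the exchange to one bromine.

Step 3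
Reactants: 4 2-bromo-4-(2-methyl-1,3-dioxolan-2-yl)-6-(trimethylsilyl)phenol
Product: 5 4-(2-methyl-1,3-dioxolan-2-yl)-2-(4,4,5,5-tetramethyl-1,3,2-dioxaborolan-2-yl)-6-(trimethylsilyl)phenol
Conditions: n-BuLi (2.2 equiv), THF, −78 → −20 °C; i-PrOBpin, −78 → 20 °C; aq. NH4Cl
Reagents that add atoms: 2-isopropoxy-4,4,5,5-tetramethyl-1,3,2-dioxaborolane, CC(C)OB1OC(C)(C)C(C)(C)O1
Why: Deprotonation and bromine–lithium exchange followed by trapping with the isopropoxyboronate (lithiation–borylation) should place boron on the carbon that becomes C8.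

Step 4
Reactants: 5 4-(2-methyl-1,3-dioxolan-2-yl)-2-(4,4,5,5-tetramethyl-1,3,2-dioxaborolan-2-yl)-6-(trimethylsilyl)phenol
Product: 6 4-(2-methyl-1,3-dioxolan-2-yl)-2-(4,4,5,5-tetramethyl-1,3,2-dioxaborolan-2-yl)-6-(trimethylsilyl)phenyl trifluoromethanesulfonate
Conditions: Tf2O, pyridine, CH2Cl2, 0 °C
Reagents that add atoms: trifluoromethanesulfonic anhydride, O=S(=O)(OS(=O)(=O)C(F)(F)F)C(F)(F)F
Why: O-sulfonylation turns the phenol oxygen into the leaving group of an ortho-silylaryl triflate, the fluoride-triggered aryne precursor.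

Step 5
Reactants: 6 4-(2-methyl-1,3-dioxolan-2-yl)-2-(4,4,5,5-tetramethyl-1,3,2-dioxaborolan-2-yl)-6-(trimethylsilyl)phenyl trifluoromethanesulfonate; 7 3-methylbut-2-enal
Product: 11 2-[2,2-dimethyl-6-(2-methyl-1,3-dioxolan-2-yl)-2H-chromen-8-yl]-4,4,5,5-tetramethyl-1,3,2-dioxaborolane, via aryne 8 (not isolated), via 2H-benzoxete 9 (not isolated), via ortho-quinone methide 10 (not isolated)
Conditions: CsF (3 equiv), 7 (4 equiv), MeCN, 25 °C
Reagents that add atoms: none
Why: Fluoride removes the trimethylsilyl group of 6 with loss of triflate to give aryne 8, whose capture by the carbonyl oxygen of 7 and collapse of the resulting aryl anion onto the oxocarbenium carbon (formal [2+2] cycloaddition) closes the four-membered 2H-benzoxete 9 (O1, C4, C4a, C8a). Thermal 4π electrocyclic opening of the O1–C4 bond gives ortho-quinone methide 10, and its 1-oxatriene (O1=C8a–C4a=C4–C3=C2) recloses by disrotatory oxa-6π electrocyclisation, so the four-membered ring is expanded by C3 and C2 into the 2H-pyran ring while the arene is regained. The closest known reaction type is the fluoride-induced coupling of 2-(trimethylsilyl)aryl triflates with α,β-unsaturated aldehydes to 2H-chromenes, itself an extension of the aryne–aldehyde route to ortho-quinone methides. No stereocentre survives, since the benzoxete carbon of 9 becomes sp2 in 10 and C2 of 11 carries two methyl groups. The step needs regioselectivity (oxygen to the aryne carbon flanked by boron, carbon to the other), which the electropositive boryl group should secure by distorting the aryne so that its neighbouring carbon is the more electrophilic one, as in amine additions to 3-borylarynes, with the inductively withdrawing ketal carbon para to that position acting in the same sense. It also needs the ring closure of 10 to outrun capture by a second aryne, which the intramolecular 6π step, the excess of 7 and the slow release of 8 from sparingly soluble CsF should secure.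

Step 6
Reactants: 11 2-[2,2-dimethyl-6-(2-methyl-1,3-dioxolan-2-yl)-2H-chromen-8-yl]-4,4,5,5-tetramethyl-1,3,2-dioxaborolane
Product: 13 1-(8-hydroxy-2,2-dimethyl-2H-chromen-6-yl)ethan-1-one, via chromenol ketal 12 (not isolated)
Conditions: 30% aq. H2O2, NaOH, THF/H2O, 0 → 20 °C; then 2 M HCl, THF, 20 °C
Reagents that add atoms: hydrogen peroxide, OO; water, O
Why: Boronate oxidation (1,2-shift of the aryl group from boron to oxygen) should give the C8 phenol at the boron-bearing carbon, and brief aqueous acid should hydrolyse the ketal without touching the chromene.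

Step 7
Reactants: 13 1-(8-hydroxy-2,2-dimethyl-2H-chromen-6-yl)ethan-1-one
Product: 14 1-{2,2-dimethyl-8-[(2-methylbut-3-en-2-yl)oxy]-2H-chromen-6-yl}ethan-1-one
Conditions: Pd(PPh3)4 (2 mol %), t-BuOCO2C(Me)2CH=CH2, THF, 4 Å molecular sieves, 0 °C
Reagents that add atoms: tert-butyl 2-methylbut-3-en-2-yl carbonate, CC(C)(C)OC(=O)OC(C)(C)C=C
Why: Tsuji–Trost O-allylation, in which zerovalent palladium ionises the tertiary carbonate and the phenoxide formed on decarboxylation should attack the more substituted allyl terminus under kinetic control at low temperature.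

Step 8
Reactants: 14 1-{2,2-dimethyl-8-[(2-methylbut-3-en-2-yl)oxy]-2H-chromen-6-yl}ethan-1-one
Product: 15 1-[8-hydroxy-2,2-dimethyl-7-(3-methylbut-2-en-1-yl)-2H-chromen-6-yl]ethan-1-one
Conditions: xylene, 140 °C
Reagents that add atoms: none
Why: Aromatic Claisen rearrangement ([3,3]) should deliver the allyl terminus to C7, the only free position ortho to the C8 oxygen, with allylic transposition to the prenyl group and tautomerisation back to the phenol.

Step 9
Reactants: 16 2,4-dihydroxybenzaldehyde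
Product: 17 2-hydroxy-4-(prop-2-en-1-yloxy)benzaldehyde
Conditions: allyl bromide (1.05 equiv), K2CO3 (1.0 equiv), acetone, 50 °C
Reagents that add atoms: allyl bromide, C=CCBr
Why: Williamson etherification should be selective for the 4-hydroxyl because the 2-hydroxyl is hydrogen-bonded to the formyl group and less nucleophilic.

Step 10
Reactants: 15 1-[8-hydroxy-2,2-dimethyl-7-(3-methylbut-2-en-1-yl)-2H-chromen-6-yl]ethan-1-one; 17 2-hydroxy-4-(prop-2-en-1-yloxy)benzaldehyde
Product: 18 (2E)-1-[8-hydroxy-2,2-dimethyl-7-(3-methylbut-2-en-1-yl)-2H-chromen-6-yl]-3-[2-hydroxy-4-(prop-2-en-1-yloxy)phenyl]prop-2-en-1-one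
Conditions: KOH, EtOH/H2O, 20 → 40 °C; then 1 M HCl to pH 6
Reagents that add atoms: none
Why: Claisen–Schmidt condensation (crossed aldol with E1cB dehydration) of the methyl ketone with the non-enolisable aldehyde should give the thermodynamically preferred (E)-enone.

Step 11
Reactants: 18 (2E)-1-[8-hydroxy-2,2-dimethyl-7-(3-methylbut-2-en-1-yl)-2H-chromen-6-yl]-3-[2-hydroxy-4-(prop-2-en-1-yloxy)phenyl]prop-2-en-1-one
Product: 19 1-[8-hydroxy-2,2-dimethyl-7-(3-methylbut-2-en-1-yl)-2H-chromen-6-yl]-3-[2-hydroxy-4-(prop-2-en-1-yloxy)phenyl]propan-1-one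
Conditions: [(Ph3P)CuH]6 (5 mol %), PhMe2SiH, t-BuOH, toluene, 20 °C; aq. NH4Cl
Reagents that add atoms: none
Why: Copper hydride conjugate reduction with protonation of the copper enolate by tert-butanol should reduce only the enone C=C and leave the prenyl, allyl and chromene alkenes, none of which is conjugated to a carbonyl.

Step 12
Reactants: 19 1-[8-hydroxy-2,2-dimethyl-7-(3-methylbut-2-en-1-yl)-2H-chromen-6-yl]-3-[2-hydroxy-4-(prop-2-en-1-yloxy)phenyl]propan-1-one
Product: 20 (1R)-1-[8-hydroxy-2,2-dimethyl-7-(3-methylbut-2-en-1-yl)-2H-chromen-6-yl]-3-[2-hydroxy-4-(prop-2-en-1-yloxy)phenyl]propan-1-ol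
Conditions: RuCl[(R,R)-TsDPEN](p-cymene) (2 mol %), HCO2Na, H2O/MeOH, 40 °C
Reagents that add atoms: none
Why: Asymmetric transfer hydrogenation, in which the ruthenium hydride and the ligand N–H deliver hydride and proton through a six-membered transition state with the ketone aryl group under the p-cymene ligand, should set the carbinol stereocentre as (R), the sense this catalyst enantiomer gives with aryl alkyl ketones.

Step 13
Reactants: 20 (1R)-1-[8-hydroxy-2,2-dimethyl-7-(3-methylbut-2-en-1-yl)-2H-chromen-6-yl]-3-[2-hydroxy-4-(prop-2-en-1-yloxy)phenyl]propan-1-ol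
Product: 21 2,2-dimethyl-7-(3-methylbut-2-en-1-yl)-6-[(2S)-7-(prop-2-en-1-yloxy)-3,4-dihydro-2H-chromen-2-yl]-2H-chromen-8-ol
Conditions: PPh3, DIAD, THF, 0 → 20 °C, high dilution
Reagents that add atoms: none
Why: Intramolecular Mitsunobu etherification, in which the ring A phenol displaces the oxyphosphonium-activated benzylic oxygen in a 6-exo-tet SN2 closure with inversion, should turn the (R)-carbinol into the (S)-configured C2 of the flavan.

Step 14
Reactants: 21 2,2-dimethyl-7-(3-methylbut-2-en-1-yl)-6-[(2S)-7-(prop-2-en-1-yloxy)-3,4-dihydro-2H-chromen-2-yl]-2H-chromen-8-ol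
Product: 22 Kazinol B, 6-[(2S)-7-hydroxy-3,4-dihydro-2H-chromen-2-yl]-2,2-dimethyl-7-(3-methylbut-2-en-1-yl)-2H-chromen-8-ol
Conditions: Pd(PPh3)4 (5 mol %), morpholine, THF, 20 °C
Reagents that add atoms: none
Why: Tsuji–Trost deallylation, in which zerovalent palladium ionises the unhindered allyl aryl ether and morpholine captures the allyl group, should free the phenol under neutral conditions that leave the benzylic ether stereocentre, the hindered chromene and the prenyl group untouched.

**Compound list**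

1 | 1-(3,5-dibromo-4-hydroxyphenyl)ethan-1-one | CC(=O)c1cc(Br)c(O)c(Br)c1 | starting material
2 | 2,6-dibromo-4-(2-methyl-1,3-dioxolan-2-yl)phenol | CC1(OCCO1)c1cc(Br)c(O)c(Br)c1 | intermediate
3 | [2,6-dibromo-4-(2-methyl-1,3-dioxolan-2-yl)phenoxy](trimethyl)silane | CC1(OCCO1)c1cc(Br)c(O[Si](C)(C)C)c(Br)c1 | intermediate
4 | 2-bromo-4-(2-methyl-1,3-dioxolan-2-yl)-6-(trimethylsilyl)phenol | CC1(OCCO1)c1cc(Br)c(O)c(c1)[Si](C)(C)C | intermediate
5 | 4-(2-methyl-1,3-dioxolan-2-yl)-2-(4,4,5,5-tetramethyl-1,3,2-dioxaborolan-2-yl)-6-(trimethylsilyl)phenol | CC1(OCCO1)c1cc(B2OC(C)(C)C(C)(C)O2)c(O)c(c1)[Si](C)(C)C | intermediate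
6 | 4-(2-methyl-1,3-dioxolan-2-yl)-2-(4,4,5,5-tetramethyl-1,3,2-dioxaborolan-2-yl)-6-(trimethylsilyl)phenyl trifluoromethanesulfonate | CC1(OCCO1)c1cc(B2OC(C)(C)C(C)(C)O2)c(OS(=O)(=O)C(F)(F)F)c(c1)[Si](C)(C)C | intermediate
7 | 3-methylbut-2-enal | CC(C)=CC=O | starting material
8 | 2-[2,3-didehydro-5-(2-methyl-1,3-dioxolan-2-yl)phenyl]-4,4,5,5-tetramethyl-1,3,2-dioxaborolane (aryne) | CC1(OCCO1)C1=CC#CC(B2OC(C)(C)C(C)(C)O2)=C1 | intermediate
9 | 2-[4-(2-methyl-1,3-dioxolan-2-yl)-2-(2-methylprop-1-en-1-yl)-2H-benzo[b]oxet-6-yl]-4,4,5,5-tetramethyl-1,3,2-dioxaborolane (racemic) | CC(C)=CC1Oc2c(B3OC(C)(C)C(C)(C)O3)cc(cc12)C1(C)OCCO1 | intermediate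
10 | 2-[(5Z)-3-(2-methyl-1,3-dioxolan-2-yl)-5-(3-methylbut-2-en-1-ylidene)-6-oxocyclohexa-1,3-dien-1-yl]-4,4,5,5-tetramethyl-1,3,2-dioxaborolane | CC(C)=C/C=C1/C=C(C=C(B2OC(C)(C)C(C)(C)O2)C1=O)C1(C)OCCO1 | intermediate
11 | 2-[2,2-dimethyl-6-(2-methyl-1,3-dioxolan-2-yl)-2H-chromen-8-yl]-4,4,5,5-tetramethyl-1,3,2-dioxaborolane | CC1(C)C=Cc2cc(cc(B3OC(C)(C)C(C)(C)O3)c2O1)C1(C)OCCO1 | intermediate
12 | 2,2-dimethyl-6-(2-methyl-1,3-dioxolan-2-yl)-2H-chromen-8-ol | CC1(C)C=Cc2cc(cc(O)c2O1)C1(C)OCCO1 | intermediate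
13 | 1-(8-hydroxy-2,2-dimethyl-2H-chromen-6-yl)ethan-1-one | CC(=O)c1cc(O)c2OC(C)(C)C=Cc2c1 | intermediate
14 | 1-{2,2-dimethyl-8-[(2-methylbut-3-en-2-yl)oxy]-2H-chromen-6-yl}ethan-1-one | CC(=O)c1cc(OC(C)(C)C=C)c2OC(C)(C)C=Cc2c1 | intermediate
15 | 1-[8-hydroxy-2,2-dimethyl-7-(3-methylbut-2-en-1-yl)-2H-chromen-6-yl]ethan-1-one | CC(=O)c1cc2C=CC(C)(C)Oc2c(O)c1CC=C(C)C | intermediate
16 | 2,4-dihydroxybenzaldehyde | O=Cc1ccc(O)cc1O | starting material
17 | 2-hydroxy-4-(prop-2-en-1-yloxy)benzaldehyde | O=Cc1ccc(OCC=C)cc1O | intermediate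
18 | (2E)-1-[8-hydroxy-2,2-dimethyl-7-(3-methylbut-2-en-1-yl)-2H-chromen-6-yl]-3-[2-hydroxy-4-(prop-2-en-1-yloxy)phenyl]prop-2-en-1-one | CC(C)=CCc1c(C(=O)/C=C/c2ccc(OCC=C)cc2O)cc2C=CC(C)(C)Oc2c1O | intermediate
19 | 1-[8-hydroxy-2,2-dimethyl-7-(3-methylbut-2-en-1-yl)-2H-chromen-6-yl]-3-[2-hydroxy-4-(prop-2-en-1-yloxy)phenyl]propan-1-one | CC(C)=CCc1c(C(=O)CCc2ccc(OCC=C)cc2O)cc2C=CC(C)(C)Oc2c1O | intermediate
20 | (1R)-1-[8-hydroxy-2,2-dimethyl-7-(3-methylbut-2-en-1-yl)-2H-chromen-6-yl]-3-[2-hydroxy-4-(prop-2-en-1-yloxy)phenyl]propan-1-ol | CC(C)=CCc1c([C@H](O)CCc2ccc(OCC=C)cc2O)cc2C=CC(C)(C)Oc2c1O | intermediate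
21 | 2,2-dimethyl-7-(3-methylbut-2-en-1-yl)-6-[(2S)-7-(prop-2-en-1-yloxy)-3,4-dihydro-2H-chromen-2-yl]-2H-chromen-8-ol | CC(C)=CCc1c([C@@H]2CCc3ccc(OCC=C)cc3O2)cc2C=CC(C)(C)Oc2c1O | intermediate
22 | Kazinol B, 6-[(2S)-7-hydroxy-3,4-dihydro-2H-chromen-2-yl]-2,2-dimethyl-7-(3-methylbut-2-en-1-yl)-2H-chromen-8-ol | CC(C)=CCc1c([C@@H]2CCc3ccc(O)cc3O2)cc2c(c1O)OC(C)(C)C=C2 | target

**Step count and risks**

Total step count: 14. Longest linear sequence: 13 steps (steps 1 to 8 and 10 to 14).

Steps most likely to fail: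

Step 5. The carbonyl oxygen may add to the wrong aryne carbon (regiochemical leakage). Fluoride may attack boron and divert the precursor by elimination towards the boron-bearing carbon or by protodeboronation. The enal may self-condense under basic fluoride, and the ortho-quinone methide may be captured by a second aryne before it closes. The fallback gives up the aryne and sets out from 1. A Heck reaction at one C–Br bond with 2-methylbut-3-en-2-ol (Pd(OAc)2, P(o-tol)3, Et3N, MeCN, 90 °C) should give 1-{3-bromo-4-hydroxy-5-[(1E)-3-hydroxy-3-methylbut-1-en-1-yl]phenyl}ethan-1-one F1. Acid-catalysed cyclodehydration (TsOH, toluene, 60 °C) should close the chromene to 1-(8-bromo-2,2-dimethyl-2H-chromen-6-yl)ethan-1-one F2. Miyaura borylation (bis(pinacolato)diboron, PdCl2(dppf), KOAc, 1,4-dioxane, 90 °C) should give 1-[2,2-dimethyl-8-(4,4,5,5-tetramethyl-1,3,2-dioxaborolan-2-yl)-2H-chromen-6-yl]ethan-1-one F3, and H2O2/NaOH oxidation of F3 comes back to the route at 13.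

Step 13. The oxyphosphonium intermediate may ionise to a benzylic cation stabilised by the para ether oxygen, so that enantiomeric purity is eroded (SN1 leakage), and elimination to the styrene may compete. The fallback closes the other C–O bond of the flavan, so that no bond to the stereocentre is made or broken, and sets out from 15. Commercial 2-bromo-4-hydroxybenzaldehyde is O-allylated (allyl bromide, K2CO3, acetone) to 2-bromo-4-(prop-2-en-1-yloxy)benzaldehyde F4. Claisen–Schmidt condensation of 15 with F4 (KOH, EtOH) should give (2E)-3-[2-bromo-4-(prop-2-en-1-yloxy)phenyl]-1-[8-hydroxy-2,2-dimethyl-7-(3-methylbut-2-en-1-yl)-2H-chromen-6-yl]prop-2-en-1-one F5. Conjugate reduction under the conditions of step 11 should give 3-[2-bromo-4-(prop-2-en-1-yloxy)phenyl]-1-[8-hydroxy-2,2-dimethyl-7-(3-methylbut-2-en-1-yl)-2H-chromen-6-yl]propan-1-one F6. Transfer hydrogenation with the enantiomeric catalyst RuCl[(S,S)-TsDPEN](p-cymene) should give (1S)-3-[2-bromo-4-(prop-2-en-1-yloxy)phenyl]-1-[8-hydroxy-2,2-dimethyl-7-(3-methylbut-2-en-1-yl)-2H-chromen-6-yl]propan-1-ol F7. Intramolecular copper-catalysed O-arylation (CuI, 3,4,7,8-tetramethyl-1,10-phenanthroline, Cs2CO3, toluene, 110 °C) then proceeds with retention at the carbinol and comes back to the route at 21.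

Step 7. The phenoxide may attack the unsubstituted allyl terminus, or the tertiary ether may re-ionise and equilibrate to the linear prenyl ether, which would deliver the wrong C-substituent in step 8. The fallback replaces the allylic substitution by propargylation and semi-hydrogenation and sets out from 13. Alkylation with 3-chloro-3-methylbut-1-yne (K2CO3, KI, CuI cat., acetone, 56 °C) should give 1-{2,2-dimethyl-8-[(2-methylbut-3-yn-2-yl)oxy]-2H-chromen-6-yl}ethan-1-one F8. Semi-hydrogenation of the terminal alkyne (H2, Pd on CaCO3 poisoned with Pb(OAc)2, quinoline, EtOAc) comes back to the route at 14.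

**Further compounds**

F1 | step 5 | 1-{3-bromo-4-hydroxy-5-[(1E)-3-hydroxy-3-methylbut-1-en-1-yl]phenyl}ethan-1-one | CC(=O)c1cc(Br)c(O)c(/C=C/C(C)(C)O)c1
F2 | step 5 | 1-(8-bromo-2,2-dimethyl-2H-chromen-6-yl)ethan-1-one | CC(=O)c1cc(Br)c2OC(C)(C)C=Cc2c1
F3 | step 5 | 1-[2,2-dimethyl-8-(4,4,5,5-tetramethyl-1,3,2-dioxaborolan-2-yl)-2H-chromen-6-yl]ethan-1-one | CC(=O)c1cc(B2OC(C)(C)C(C)(C)O2)c2OC(C)(C)C=Cc2c1
F4 | step 13 | 2-bromo-4-(prop-2-en-1-yloxy)benzaldehyde | O=Cc1ccc(OCC=C)cc1Br
F5 | step 13 | (2E)-3-[2-bromo-4-(prop-2-en-1-yloxy)phenyl]-1-[8-hydroxy-2,2-dimethyl-7-(3-methylbut-2-en-1-yl)-2H-chromen-6-yl]prop-2-en-1-one | CC(C)=CCc1c(C(=O)/C=C/c2ccc(OCC=C)cc2Br)cc2C=CC(C)(C)Oc2c1O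
F6 | step 13 | 3-[2-bromo-4-(prop-2-en-1-yloxy)phenyl]-1-[8-hydroxy-2,2-dimethyl-7-(3-methylbut-2-en-1-yl)-2H-chromen-6-yl]propan-1-one | CC(C)=CCc1c(C(=O)CCc2ccc(OCC=C)cc2Br)cc2C=CC(C)(C)Oc2c1O
F7 | step 13 | (1S)-3-[2-bromo-4-(prop-2-en-1-yloxy)phenyl]-1-[8-hydroxy-2,2-dimethyl-7-(3-methylbut-2-en-1-yl)-2H-chromen-6-yl]propan-1-ol | CC(C)=CCc1c([C@@H](O)CCc2ccc(OCC=C)cc2Br)cc2C=CC(C)(C)Oc2c1O
F8 | step 7 | 1-{2,2-dimethyl-8-[(2-methylbut-3-yn-2-yl)oxy]-2H-chromen-6-yl}ethan-1-one | CC(=O)c1cc(OC(C)(C)C#C)c2OC(C)(C)C=Cc2c1
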